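**Retrosynthetic overview**
1. Target 16 ⇐ 15 by O‑benzyl hydrogenolysis (last step) ⇐ 14 by acetylation of its single free phenol. The two resorcinol oxygens are kept different (Bn / MOM) from compound 11 onward, so the mono‑acetate is never made statistically.
2. Aryl–CH2 bond: CuI‑catalysed opening of (S)‑2‑dodecyloxirane 5 at its CH2 by aryl Grignard 12 (from 11).
3. 5 ⇐ (S)‑chlorohydrin 4 ⇐ ketoreductase reduction of the achiral chloromethyl ketone 3 (the only stereocentre is set here) ⇐ C12H25MgBr 1 + chloro‑Weinreb amide 2.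
4. 11 ⇐ 3,5‑dibromophenol 6 by O‑benzylation, conversion of one C–Br into C–OH (Br/Li exchange–borylation–oxidation), and MOM protection.
5. Rings: the benzene ring is bought. The only ring formed is the oxirane of 5 (step 3), opened again in step 7.

Assumption: compounds 1, 2 and 6 are taken as commercial (all achiral); the target's single stereocentre is (S), as read from the SMILES.

**Route**

Step 1
Reactants: 1 dodecylmagnesium bromide (C12H25MgBr); 2 2‑chloro‑N‑methoxy‑N‑methylacetamide
Product: 3 1‑chlorotetradecan‑2‑one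
Conditions: THF/Et2O, −20 → 0 °C; then 1 M HCl
Reagents that add atoms: none
Why: Weinreb ketone synthesis: the N‑methoxy‑N‑methylamide accepts only one equivalent of Grignard reagent, so no tertiary alcohol forms, and at −20 °C acyl addition outruns displacement of the primary chloride.

Step 2
Reactants: 3 1‑chlorotetradecan‑2‑one
Product: 4 (2S)‑1‑chlorotetradecan‑2‑ol
Conditions: ketoreductase (NADPH‑dependent alcohol dehydrogenase, taken from a screening panel to deliver the (2S) alcohol), NADP+ (cat.), MgCl2 (1 mM), iPrOH (30% v/v)/K2HPO4–KH2PO4 buffer pH 7.0, 30 °C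
Reagents that add atoms: none
Why: Biocatalytic asymmetric ketone reduction: the enzyme places CH2Cl in its small pocket and the dodecyl chain in its large pocket and delivers hydride from NADPH (recycled from 2‑propanol) to the re face of the prochiral carbonyl, which gives the (S)‑chlorohydrin because CH2Cl outranks the alkyl chain, typically in >99% ee.

Step 3
Reactants: 4 (2S)‑1‑chlorotetradecan‑2‑ol
Product: 5 (2S)‑2‑dodecyloxirane
Conditions: NaOH (1.5 equiv), EtOH/H2O, 0 °C → rt
Reagents that add atoms: none
Why: Intramolecular Williamson etherification (SN2 of the alkoxide on CH2Cl); the stereocentre only carries the nucleophilic oxygen, so its configuration is retained.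

Step 4
Reactants: 6 3,5‑dibromophenol
Product: 7 1‑(benzyloxy)‑3,5‑dibromobenzene
Conditions: BnBr (1.1 equiv), K2CO3 (1.5 equiv), acetone, reflux
Reagents that add atoms: benzyl bromide, BrCc1ccccc1
Why: Williamson ether synthesis on the phenoxide; the benzyl ether survives every later step and is removed last under neutral conditions.

Step 5
Reactants: 7 1‑(benzyloxy)‑3,5‑dibromobenzene
Product: 10 3‑(benzyloxy)‑5‑bromophenol, via aryllithium 8 (not isolated), via dimethyl arylboronate 9 (not isolated)
Conditions: n‑BuLi (1.05 equiv), Et2O, −78 °C; B(OMe)3, −78 °C → rt; then 30% aq. H2O2, 0 °C → rt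
Reagents that add atoms: hydrogen peroxide, OO
Why: Bromine–lithium exchange at −78 °C stops after one bromine because the aryllithium resists a second exchange, and the derived boronate is oxidised with aryl migration from boron to oxygen (lithiation–borylation–oxidation), so exactly one C–Br becomes C–OH without a statistical step.

Step 6
Reactants: 10 3‑(benzyloxy)‑5‑bromophenol
Product: 11 1‑(benzyloxy)‑3‑bromo‑5‑(methoxymethoxy)benzene
Conditions: MOMCl (1.3 equiv), K2CO3 (2 equiv), acetone, 0 °C → rt
Reagents that add atoms: chloromethyl methyl ether, COCCl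
Why: O‑alkylation of the phenoxide gives a MOM acetal that is inert to Grignard chemistry and can later be removed by mild acid without touching the benzyl ether.

Step 7
Reactants: 11 1‑(benzyloxy)‑3‑bromo‑5‑(methoxymethoxy)benzene; 5 (2S)‑2‑dodecyloxirane
Product: 13 (2S)‑1‑[3‑(benzyloxy)‑5‑(methoxymethoxy)phenyl]tetradecan‑2‑ol, via arylmagnesium bromide 12 (not isolated)
Conditions: Mg, I2 (cat.), THF, 40 °C; then CuI (10 mol %), 5 (0.7 equiv), THF, −30 → 0 °C; H2O/aq. NH4Cl
Reagents that add atoms: none
Why: Copper‑catalysed SN2 opening of a terminal epoxide by an aryl Grignard reagent occurs only at the unsubstituted CH2, so the C–O stereocentre of 5 is carried over unchanged as the (S)‑carbinol.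

Step 8
Reactants: 13 (2S)‑1‑[3‑(benzyloxy)‑5‑(methoxymethoxy)phenyl]tetradecan‑2‑ol
Product: 14 3‑(benzyloxy)‑5‑[(2S)‑2‑hydroxytetradecyl]phenol
Conditions: HCl (cat.), MeOH, 40 °C
Reagents that add atoms: none
Why: Acid‑catalysed transacetalisation to methanol removes the MOM group, while the benzyl ether and the non‑benzylic secondary alcohol are inert and cannot ionise or epimerise.

Step 9
Reactants: 14 3‑(benzyloxy)‑5‑[(2S)‑2‑hydroxytetradecyl]phenol
Product: 15 3‑(benzyloxy)‑5‑[(2S)‑2‑hydroxytetradecyl]phenyl acetate
Conditions: Ac2O (1.05 equiv), Et3N (1.2 equiv), CH2Cl2, 0 °C (no DMAP)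
Reagents that add atoms: acetic anhydride, CC(=O)OC(C)=O
Why: Chemoselective O‑acylation: Et3N deprotonates only the phenol, and the phenoxide is acetylated at 0 °C far faster than the hindered secondary alcohol in the absence of an acyl‑transfer catalyst.

Step 10
Reactants: 15 3‑(benzyloxy)‑5‑[(2S)‑2‑hydroxytetradecyl]phenyl acetate
Product: 16 3‑hydroxy‑5‑[(2S)‑2‑hydroxytetradecyl]phenyl acetate
Conditions: H2 (1 atm), 10% Pd/C, EtOAc, rt
Reagents that add atoms: none
Why: Catalytic hydrogenolysis of the benzyl aryl ether under neutral aprotic conditions leaves the aryl acetate, the secondary alcohol and the stereocentre untouched.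

**Compound list**
1 | dodecylmagnesium bromide | CCCCCCCCCCCC[Mg]Br | starting material
2 | 2‑chloro‑N‑methoxy‑N‑methylacetamide | CON(C)C(=O)CCl | starting material
3 | 1‑chlorotetradecan‑2‑one | CCCCCCCCCCCCC(=O)CCl | intermediate
4 | (2S)‑1‑chlorotetradecan‑2‑ol | CCCCCCCCCCCC[C@H](O)CCl | intermediate
5 | (2S)‑2‑dodecyloxirane | CCCCCCCCCCCC[C@H]1CO1 | intermediate
6 | 3,5‑dibromophenol | Oc1cc(Br)cc(Br)c1 | starting material
7 | 1‑(benzyloxy)‑3,5‑dibromobenzene | Brc1cc(Br)cc(OCc2ccccc2)c1 | intermediate
8 | [3‑(benzyloxy)‑5‑bromophenyl]lithium | [Li]c1cc(Br)cc(OCc2ccccc2)c1 | intermediate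
9 | dimethyl [3‑(benzyloxy)‑5‑bromophenyl]boronate | COB(OC)c1cc(Br)cc(OCc2ccccc2)c1 | intermediate
10 | 3‑(benzyloxy)‑5‑bromophenol | Oc1cc(Br)cc(OCc2ccccc2)c1 | intermediate
11 | 1‑(benzyloxy)‑3‑bromo‑5‑(methoxymethoxy)benzene | COCOc1cc(Br)cc(OCc2ccccc2)c1 | intermediate
12 | [3‑(benzyloxy)‑5‑(methoxymethoxy)phenyl]magnesium bromide | COCOc1cc([Mg]Br)cc(OCc2ccccc2)c1 | intermediate
13 | (2S)‑1‑[3‑(benzyloxy)‑5‑(methoxymethoxy)phenyl]tetradecan‑2‑ol | CCCCCCCCCCCC[C@H](O)Cc1cc(OCOC)cc(OCc2ccccc2)c1 | intermediate
14 | 3‑(benzyloxy)‑5‑[(2S)‑2‑hydroxytetradecyl]phenol | CCCCCCCCCCCC[C@H](O)Cc1cc(O)cc(OCc2ccccc2)c1 | intermediate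
15 | 3‑(benzyloxy)‑5‑[(2S)‑2‑hydroxytetradecyl]phenyl acetate | CCCCCCCCCCCC[C@H](O)Cc1cc(OC(C)=O)cc(OCc2ccccc2)c1 | intermediate
16 | 3‑hydroxy‑5‑[(2S)‑2‑hydroxytetradecyl]phenyl acetate | CCCCCCCCCCCC[C@H](O)Cc1cc(O)cc(OC(C)=O)c1 | target

**Totals**
Total steps: 10. Longest linear sequence: 7 steps (steps 1, 2, 3, 7, 8, 9, 10 from 1 and 2; the aryl branch, steps 4, 5, 6, 7, 8, 9, 10 from 6, is equally long).

**Three steps most likely to fail, with fallbacks**

Step 2 (ketoreductase reduction). The C14 chloroketone is very lipophilic, so the enzyme may turn it over slowly or give ee below specification. The fallback sets out from 3 and comes back at 5. Ketone 3 is reduced without stereocontrol (NaBH4, MeOH, 0 °C) to racemic 1‑chlorotetradecan‑2‑ol F1, which is closed with NaOH to racemic 2‑dodecyloxirane F2. F2 is then resolved by Jacobsen hydrolytic kinetic resolution with (S,S)‑(salen)Co(OAc) (trivalent cobalt, 0.5 mol %), H2O (0.55 equiv), THF, 0 °C → rt. This catalyst enantiomer hydrolyses the (R)‑epoxide and leaves 5 (at most 50%, >99% ee), which is separated from the hydrolysed enantiomer by chromatography or distillation.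

Step 5 (one‑pot Br/Li exchange–borylation–oxidation). Double exchange, butylation of the aryllithium by n‑BuBr, or incomplete oxidation can erode the yield. The fallback sets out from 7 (together with 5) and comes back at 14, bypassing steps 5 to 8. Bromine–magnesium exchange on 7 with iPrMgCl·LiCl (THF, 0 °C → rt) gives [3‑(benzyloxy)‑5‑bromophenyl]magnesium chloride F3. F3 opens epoxide 5 under CuI catalysis (10 mol %, −30 → 0 °C) to (2S)‑1‑[3‑(benzyloxy)‑5‑bromophenyl]tetradecan‑2‑ol F4. The remaining bromide is then turned into the phenol by palladium‑catalysed hydroxylation (Pd2(dba)3, zerovalent palladium, tBuXPhos, KOH, 1,4‑dioxane/H2O, 100 °C), giving 14. Here the second bromine acts as the masked phenol and no MOM group is needed.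

Step 7 (Grignard formation and copper‑catalysed epoxide opening). Sluggish initiation on the electron‑rich bromide, biaryl formation, or bromohydrin from magnesium halide opening of 5 are the likely problems. The fallback sets out from 11 (together with 5) and comes back at 13. Bromine–lithium exchange on 11 (n‑BuLi, THF, −78 °C) gives [3‑(benzyloxy)‑5‑(methoxymethoxy)phenyl]lithium F5. Epoxide 5 and then BF3·OEt2 are added at −78 °C, so the epoxide is activated by the Lewis acid instead of the nucleophile being activated by copper, and no magnesium halide is present. The mixture is quenched cold so that the MOM acetal survives, and attack at the terminal CH2 gives 13 with the stereocentre untouched.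

**Further compounds**
F1 | step 2 | racemic 1‑chlorotetradecan‑2‑ol | CCCCCCCCCCCCC(O)CCl
F2 | step 2 | racemic 2‑dodecyloxirane | CCCCCCCCCCCCC1CO1
F3 | step 5 | [3‑(benzyloxy)‑5‑bromophenyl]magnesium chloride | Cl[Mg]c1cc(Br)cc(OCc2ccccc2)c1
F4 | step 5 | (2S)‑1‑[3‑(benzyloxy)‑5‑bromophenyl]tetradecan‑2‑ol | CCCCCCCCCCCC[C@H](O)Cc1cc(Br)cc(OCc2ccccc2)c1
F5 | step 7 | [3‑(benzyloxy)‑5‑(methoxymethoxy)phenyl]lithium | [Li]c1cc(OCOC)cc(OCc2ccccc2)c1
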